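**Assumptions:** The stereocentre in the SMILES decodes as (2S), with CIP order O1 > C1' > C3 > H. 7-Hydroxychromone, tributyl(prenyl)stannane and (S)-MeO-F12-BIPHEP are taken as purchasable.

## Retrosynthetic overview
1. The target comes from a buffered global desilylation of its 7,4'-bis-TBS ether.
2. The key disconnection is the C2–C1' bond, not the chalcone/oxa-Michael C–O bond. A Rh(I)/chiral diphosphine catalyses enantioselective 1,4-addition of a fully prenylated arylboronic acid to a fully prenylated chromone, joining the halves and setting 2S in one step.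
3. The chromone half comes from 7-hydroxychromone by C8 iodination, Stille prenylation and O-silylation.
4. The boronic acid half comes from 4-iodophenol by one-pot o,o'-diprenylation in water, O-silylation and I→B exchange.
5. No ring is built. The A/C bicycle is bought as the γ-pyrone, the B ring arrives intact, and the C ring becomes the dihydropyranone in the key step.

## Route

**Step 1**
Reactants: 1, 7-hydroxy-4H-chromen-4-one; 2, N-iodosuccinimide
Product: 3, 7-hydroxy-8-iodo-4H-chromen-4-one
Conditions: NIS (1.0 equiv), TsOH (10 mol %), MeCN, 0 °C → rt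
Reagents that add atoms: N-iodosuccinimide, O=C1CCC(=O)N1I
Why: This is an electrophilic aromatic iodination in which the 7-OH directs ortho, C8 is favoured over C6 because the C7–C8 bond has the higher double-bond character (as in 7-hydroxycoumarins), and the electron-poor pyrone C=C stays untouched.

**Step 2**
Reactants: 3; 4, tributyl(3-methylbut-2-en-1-yl)stannane
Product: 5, 7-hydroxy-8-(3-methylbut-2-en-1-yl)-4H-chromen-4-one
Conditions: 4 (1.3 equiv), Pd2(dba)3 (2.5 mol %), AsPh3 (20 mol %), DMF, 60 °C; aq KF work-up
Reagents that add atoms: tributyl(prenyl)stannane, CCCC[Sn](CCCC)(CCCC)CC=C(C)C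
Why: This Migita–Kosugi–Stille coupling runs under neutral conditions that spare the free phenol and the base-sensitive γ-pyrone, and reductive elimination from the aryl(η3-prenyl)Pd species at the unsubstituted terminus gives the linear prenyl group.

**Step 3**
Reactants: 5; 6, tert-butyldimethylsilyl chloride
Product: 7, 7-[(tert-butyldimethylsilyl)oxy]-8-(3-methylbut-2-en-1-yl)-4H-chromen-4-one
Conditions: TBSCl, imidazole, DMF, rt
Reagents that add atoms: TBSCl, CC(C)(C)[Si](C)(C)Cl
Why: This standard phenol O-silylation removes the acidic 7-OH, which would otherwise form a deactivating phenoxide or protonate Ar–Rh, and uses a group that fluoride later removes without acid or base.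

**Step 4**
Reactants: 8, 4-iodophenol; 9, prenyl bromide (1-bromo-3-methylbut-2-ene)
Product: 10, 4-iodo-2,6-bis(3-methylbut-2-en-1-yl)phenol
Conditions: 9 (2.5 equiv, portionwise), KOH (3 equiv), H2O, rt, vigorous stirring
Reagents that add atoms: prenyl bromide, CC(C)=CCBr (two equivalents incorporated)
Why: This is a double ortho C-alkylation of a phenoxide in water, where hydrogen-bond solvation masks the oxygen so SN2 occurs through the ortho carbons, the para position is blocked by iodine, and O-prenyl and mono-prenyl by-products are removed by chromatography.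

**Step 5**
Reactants: 10; 6, TBSCl
Product: 11, tert-butyl[4-iodo-2,6-bis(3-methylbut-2-en-1-yl)phenoxy]dimethylsilane
Conditions: NaH, THF, 0 °C; then TBSCl, rt
Reagents that add atoms: TBSCl, CC(C)(C)[Si](C)(C)Cl
Why: Silylating the preformed sodium phenoxide overcomes the 2,6-disubstitution, and the acid-free conditions avoid cyclisation of the o-prenylphenol to a chroman.

**Step 6**
Reactants: 11; 12, triisopropyl borate
Product: 13, {4-[(tert-butyldimethylsilyl)oxy]-3,5-bis(3-methylbut-2-en-1-yl)phenyl}boronic acid
Conditions: B(OiPr)3 (1.5 equiv), n-BuLi (1.1 equiv, in-situ quench), THF, −78 °C → rt; sat. aq NH4Cl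
Reagents that add atoms: triisopropyl borate, CC(C)OB(OC(C)C)OC(C)C; water, O
Why: Iodine–lithium exchange followed by borate trapping and hydrolysis is fast at −78 °C, the aryllithium is para to OTBS so silyl migration is impossible, and the prenyl groups are inert.

**Step 7 (key step)**
Reactants: 7; 13 (1.8 equiv, added in two portions)
Product: 14, (2S)-7-[(tert-butyldimethylsilyl)oxy]-2-{4-[(tert-butyldimethylsilyl)oxy]-3,5-bis(3-methylbut-2-en-1-yl)phenyl}-8-(3-methylbut-2-en-1-yl)-2,3-dihydro-4H-chromen-4-one
Conditions: [RhCl(C2H4)2]2 (2.5 mol %), (S)-MeO-F12-BIPHEP (5.5 mol %), KOH (10 mol %), CH2Cl2/H2O 10:1, 25 °C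
Reagents that add atoms: boronic acid 13 (aryl group), CC(C)=CCc1cc(B(O)O)cc(CC=C(C)C)c1O[Si](C)(C)C(C)(C)C; water supplies only H at C3
Why: In this Hayashi–Miyaura asymmetric 1,4-addition to a chromone, the electron-poor diphosphine makes Ar–Rh insertion fast at rt so retro-oxa-Michael racemisation and 1,2-over-addition are suppressed, and the (S)-biaryl diphosphine delivers aryl to the same enone face that gives (S)-3-arylcyclohexanones, which maps onto 2S here (to be checked by chiral HPLC and CD).

**Step 8**
Reactants: 14
Product: 15, (2S)-sophoranone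
Conditions: TBAF/AcOH (1:1.2, 3 equiv), THF, 0 °C → rt
Reagents that add atoms: none
Why: Fluoride cleaves both aryl silyl ethers, and the acetic acid buffer protonates the phenoxides as they form, so neither base-induced ring opening and racemisation at C2 nor acid-induced prenyl-to-chroman cyclisation can occur.

## Compound list

| No. | Name | SMILES | Role |
|---|---|---|---|
| 1 | 7-hydroxychromone | O=C1C=COc2cc(O)ccc12 | starting material |
| 2 | N-iodosuccinimide | O=C1CCC(=O)N1I | starting material (reagent) |
| 3 | 7-hydroxy-8-iodochromone | O=C1C=COc2c(I)c(O)ccc12 | intermediate |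
| 4 | tributyl(prenyl)stannane | CCCC[Sn](CCCC)(CCCC)CC=C(C)C | starting material |
| 5 | 7-hydroxy-8-prenylchromone | O=C1C=COc2c(CC=C(C)C)c(O)ccc12 | intermediate |
| 6 | TBSCl | CC(C)(C)[Si](C)(C)Cl | starting material (reagent) |
| 7 | 7-TBSO-8-prenylchromone | O=C1C=COc2c(CC=C(C)C)c(O[Si](C)(C)C(C)(C)C)ccc12 | intermediate |
| 8 | 4-iodophenol | Oc1ccc(I)cc1 | starting material |
| 9 | prenyl bromide | CC(C)=CCBr | starting material |
| 10 | 4-iodo-2,6-diprenylphenol | CC(C)=CCc1cc(I)cc(CC=C(C)C)c1O | intermediate |
| 11 | 4-iodo-2,6-diprenylphenyl TBS ether | CC(C)=CCc1cc(I)cc(CC=C(C)C)c1O[Si](C)(C)C(C)(C)C | intermediate |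
| 12 | triisopropyl borate | CC(C)OB(OC(C)C)OC(C)C | starting material (reagent) |
| 13 | 4-TBSO-3,5-diprenylphenylboronic acid | CC(C)=CCc1cc(B(O)O)cc(CC=C(C)C)c1O[Si](C)(C)C(C)(C)C | intermediate |
| 14 | (2S)-7,4'-bis-O-TBS-sophoranone | CC(C)=CCc1cc([C@@H]2CC(=O)c3ccc(O[Si](C)(C)C(C)(C)C)c(CC=C(C)C)c3O2)cc(CC=C(C)C)c1O[Si](C)(C)C(C)(C)C | intermediate |
| 15 | (2S)-sophoranone | CC(C)=CCc1cc([C@@H]2CC(=O)c3ccc(O)c(CC=C(C)C)c3O2)cc(CC=C(C)C)c1O | target |

## Summary
Total steps: 8. Longest linear sequence: 5 (steps 1→2→3→7→8 or 4→5→6→7→8).

**Steps most likely to fail, with fallbacks**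

1. **Step 7.**
   - Risks: the 7-oxy-8-alkyl chromone is an electron-rich, hindered acceptor; 13 may protodeboronate; 1,2-over-addition may occur; ee may erode through ring opening.
   - Fallback: set the stereocentre as a benzylic carbinol and form the C–O bond last. Formylate 11 (n-BuLi, then DMF). Run an enantioselective boron-enolate aldol with 2-hydroxy-3-prenyl-4-silyloxyacetophenone to give the (R)-β-hydroxyketone. Close the pyranone by intramolecular Mitsunobu etherification with inversion to 2S.

2. **Step 4.**
   - Risks: mixtures of O-, mono-C- and di-C-prenylated products, and a low yield.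
   - Fallback: install the prenyl groups by coupling and the boron by C–H activation. Silylate 2,6-dibromophenol and carry out a double Stille coupling with 4. Then use Ir-catalysed C–H borylation ([Ir(OMe)(cod)]2/dtbpy, B2pin2), which can reach only the unhindered C4–H.

3. **Step 2, together with the C8 selectivity of step 1.**
   - Risks: linear versus reverse-prenyl coupling on a di-ortho-substituted iodide, and C6 or di-iodination in step 1.
   - Fallback: replace both steps with a sigmatropic route. O-alkylate 1 with 3-chloro-3-methylbut-1-yne (CuCl2/DBU) and semi-hydrogenate over Lindlar catalyst to the 1,1-dimethylallyl ether. A thermal aromatic Claisen rearrangement then places a linear prenyl group at C8 by [3,3] transposition, giving 5.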